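## Structural features

The target is a C2-symmetric 3,3''-biflavanone: two 7-hydroxy-2-(4-hydroxyphenyl)chroman-4-one (liquiritigenin) units, each built from a resorcinol-derived ring A fused to a dihydropyranone ring C with a 4-hydroxyphenyl ring B at C2, joined by one single bond between C3 and C3''. The four stereocentres form one unbroken chain C2–C3–C3''–C2''. A CIP reading of the SMILES gives (2R,3S,2''R,3''S): C2 and C3 are trans in each ring C, and the halves are homochiral, so the compound is chiral and not meso. C3 and C3'' are each alpha to a ketone and beta to an aryloxy leaving group, so base can epimerize them or open ring C by retro-oxa-Michael reaction. The free phenols, two of them para to a benzylic C2–O1 bond, are sensitive to oxidants. The real difficulty is the C3–C3'' bond between two tertiary, epimerizable carbons, which must be made with the right relative and absolute configuration; the C2–O1 bonds are easier because 2,3-trans is the more stable arrangement. Read as two chalcones, C3/C3'' are the alpha carbons and C2/C2'' the beta carbons of two isoliquiritigenin units. The key step uses this by joining both pairs in a head-to-head cyclobutane whose surplus C2–C2'' bond lies between two 4-oxyphenyl rings B and can be cut oxidatively while each ring-A 2'-hydroxyl closes ring C.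

## Logic of the disconnections

**9 to 8.** The bonds cut are O1–C2 and O1''–C2''. Each is the product of an oxa-conjugate addition of a ring-A hydroxyl to the exocyclic carbon of a para-quinone methide, and the trans ring is both the chair-like kinetic and the thermodynamic outcome. This removes both heterocycles and reduces the stereochemical problem to C3/C3'' in 8. The forward step must generate 8 without base and trap it before C3–H shifts.

**8 to 7.** In the retrosynthetic sense the C2–C2'' bond is re-formed, because 8 is the two-electron oxidation product of a 1,2-bis(4-hydroxyphenyl)cyclobutane. The gain is that the fragile, acyclic C3–C3'' pair of 8 becomes two carbons of a rigid four-membered ring in 7, which is a formal [2+2] dimer. The forward step must oxidize only the ring-B phenols and break C2–C2'' while leaving C3–C3'' intact.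

**7 to 6.** Four O–Si bonds are cut. Free ring-B and 4'-phenols would compete for the Lewis acid in the key step, so they are masked. The skeleton is unchanged. The forward desilylation must not create phenoxides, which could open the strained ring at C2–C3.

**6 to two molecules of 5.** The bonds cut are C2–C2'' and C3–C3'', the cyclobutane retron of two identical enones joined alpha to alpha and beta to beta. This halves the molecule and removes the ring and all four stereocentres, leaving an achiral, planar precursor. The forward step must be head-to-head, all-trans and selective for one enantiomer.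

**5 to 3 and 4.** Two O–Si bonds are cut. The forward silylation must take the 4- and 4'-hydroxyls and leave the chelated 2'-hydroxyl free, since that group is the binding site in the key step and the nucleophile in the last step.

**3 to 1 and 2.** The C2=C3 double bond is cut (aldol condensation retron), giving two commercial aromatics. The forward condensation must tolerate three free phenols and give the E-enone.

## Other disconnections considered

**Alternative 1:** The cut is at C4–C4a and C4''–C4a'', the aryl–carbonyl bonds of both rings C, with the 1,4-diketone C4–C3–C3''–C4'' stored as the four carbons of a furan.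
- Forward key step: the dibromide A1, a 3,4-disubstituted furan with two benzylic 2-bromoaryl ethers, would be treated with Pd(OAc)2, PCy3·HBF4, pivalic acid and K2CO3. Oxidative addition of zerovalent palladium into each C–Br bond, pivalate-assisted metalation of the adjacent furan alpha C–H and reductive elimination would close both pyran rings to the pentacyclic furan A2.
- In favour: the C3–C3'' bond comes with the furan. The reaction class of the key step is well documented, and on this point the alternative is the better plan, since the photodimerization chosen here has no direct model. Only C2 and C2'' need reagent control, because C3 and C3'' would be set last by protonation next to fixed C2 centres.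
- Against: the benzylic ether carbons of A1 are flanked by a furan and a 4-alkoxyphenyl ring and should ionize easily. Their construction from a 1,4-related diol competes with cyclodehydration to a bicyclic ether. A2 is still an oxidation and a reduction away from the diketone, because a 2,5-diarylfuran does not simply hydrolyse. Four benzyl ethers must then be removed next to two benzylic C2–O1 bonds.
- Comparison: structurally, A2 already holds rings A, B and C and both C–O stereocentres, whereas 6 holds C3/C3'' but not ring C. Mechanistically, A2 arises by closed-shell organopalladium chemistry and 6 by a triplet diradical. In step count the alternative needs roughly twice the five operations of the chosen plan.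

**Alternative 2:** The cut removes C2–C3 and C2''–C3'' together, leaving an E,E-diene whose inner carbons become C3 and C3''.
- Forward key step: the bis(benzyl) ether A3, a (2S,7S)-octa-3,5-diene-2,7-diol carrying 4-(triisopropylsilyloxy)benzyl groups on both oxygens, would be deprotonated at both benzylic carbons with excess n-BuLi in THF at low temperature. Two successive suprafacial [2,3]-Wittig shifts, through envelope transition states with the methyl group outside, would pass the carbinol chirality to the inner diene carbons and give the anti,anti diol A4 with two E-propenyl groups.
- In favour: four stereocentres and two C–C bonds arise in one operation, which equals the chosen plan. The C2–O bonds exist as ordinary alkoxides and never pass through a quinone methide, which is better than the chosen plan. No photochemistry is needed.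
- Against: the second shift must occur on a species that is already an alkoxide, and the [1,2]-shift competes. The anti preference of benzylic carbanions with E-alkenes is not reliably high. A3 needs enantiopure carbinol centres; the (S,S) assignment follows from the suprafacial model and would have to be confirmed.
- Comparison: structurally, A4 has neither ring A nor the C4 carbonyls. Each propenyl group must be cleaved, the hydroxy aldehydes (which would close to bis-lactols) arylated and reoxidized, and ring C closed by intramolecular O-arylation, all on epimerizable centres. Mechanistically it is an anionic pericyclic process under substrate control, against catalyst control in the chosen plan. In step economy it is clearly longer, well over ten steps.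

**Alternative 3:** The cut takes out each ring A through its two bonds (C4–C4a and O1–C8a and their counterparts), so the oxygenated core C2–C3–C3''–C2'' appears as a bis-lactone traced back to a racemizing 2,3-diaroylsuccinate.
- Forward key step: the diester A5 would be reduced with RuCl(p-cymene)[(R,R)-TsDPEN] in HCO2H/Et3N. Both aryl ketones are reduced while the alpha carbons equilibrate through the beta-keto ester enols, and each new hydroxyl acylates the ester of the other half to give the cis-fused exo,exo-dilactone A6.
- In favour: A5 is reached in two conventional steps, which equals the access to 5. The catalyst is commercial and dynamic kinetic transfer hydrogenation of beta-keto esters is an established reaction class, so on precedent this alternative is better than the chosen key step. Four stereocentres in one catalytic step is equal.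
- Against:
  - (a) After the first lactonization the second reduction is no longer an independent dynamic resolution. C3'' must satisfy both the catalyst and the cis ring fusion dictated by the already fixed C3, so a mismatched case can arise.
  - (b) Read with the lactone carbonyls as the future C4 and C4'', A6 carries C2 and C2'' in the sense of 9 but C3 and C3'' in the opposite sense: an aryl group cis to the ring-fusion hydrogen corresponds to a 2,3-cis ring C. Both alpha centres would need later epimerization under base, which is downhill but is applied to a compound prone to retro-oxa-Michael opening.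
  - (c) Each lactone must be opened by one equivalent of an ortho-functionalized aryl nucleophile without over-addition or retro-aldol cleavage, ring C closed by O-arylation, and the benzyl ethers removed.
- Comparison: structurally, A6 holds the four-carbon core but neither ring A nor ring C. Mechanistically it is a closed-shell hydride transfer with dynamic resolution, against a triplet cycloaddition. In steps it needs about nine to ten against five.

Key step: step 3

Assumption: the sense of induction of the scandium–pybox complex in a chalcone homodimerization cannot be derived with certainty, so t-Bu-pybox is used as the enantiomer leading to (1R,2R,3S,4S)-6.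

Check of the structures: 5 is the 4,4'-bis-silyl ether with free 2'-OH. 6 is all-trans and carries C3 and C3'' in the same spatial sense as 9, although the CIP letters change from R in 6, 7 and 8 to S in 9 because the substituent priorities change. Neither structure needed correction, and the TBS groups are kept.

## Route

Step 1
Reactants: 1 2,4-dihydroxyacetophenone; 2 4-hydroxybenzaldehyde
Product: 3 isoliquiritigenin
Conditions: KOH (60% aq, excess), EtOH, 0 °C → rt; then 2 M HCl, 0 °C, to pH 3
Reagents that add atoms: none
Why: Claisen–Schmidt (crossed aldol) condensation; the methyl ketone enolate adds to the aldehyde and E1cB loss of water gives the E-enone under thermodynamic control. In strong base the 2'-oxygen is a phenoxide and ring closure to the flavanone is suppressed; cold acidification avoids it on work-up.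

Step 2
Reactants: 3 isoliquiritigenin; 4 tert-butyldimethylsilyl chloride
Product: 5 4,4'-bis-O-TBS-isoliquiritigenin
Conditions: TBSCl (2.2 equiv), imidazole (4.5 equiv), DMF, 0 °C → rt
Reagents that add atoms: tert-butyldimethylsilyl chloride (4), CC(C)(C)[Si](C)(C)Cl
Why: Imidazole-promoted O-silylation of phenols; the 2'-hydroxyl is tied up in a six-membered hydrogen bond to the ketone and is the least nucleophilic, so two equivalents of silyl chloride should take only the 4- and 4'-hydroxyls.

Step 3
Reactants: 5 4,4'-bis-O-TBS-isoliquiritigenin (two molecules)
Product: 6 all-trans head-to-head cyclobutane dimer (1R,2R,3S,4S)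
Conditions: Ru(bpy)3(PF6)2 (2.5 mol%), Sc(OTf)3 (10 mol%), t-Bu-pybox (15 mol%, enantiomer chosen for the configuration of 6), i-PrOAc/MeCN 3:1 (0.2 M), degassed, blue LEDs (450 nm), rt
Reagents that add atoms: none
Why: Proposed new method: the closest known reaction type is the Lewis-acid-enabled, triplet-sensitized enantioselective [2+2] cycloaddition of 2'-hydroxychalcones with styrenes and dienes, extended here to a second chalcone as the alkene partner; chelation of the 2'-hydroxy ketone of 5 to the Sc(OTf)3–pybox complex should lower its triplet energy below that of excited Ru(bpy)3(PF6)2, so only catalyst-bound 5 is sensitized and free 5 gives no racemic background. The bound triplet enone should bond through its beta carbon to the beta carbon of a ground-state molecule of 5 (C2–C2''), because this places both unpaired electrons alpha to a carbonyl in a 1,4-diradical, and that is the head-to-head regiochemistry required. The four-membered ring then closes by intersystem crossing and radical recombination at C3–C3'', a stepwise, non-concerted closure to which no Baldwin class applies. The configuration at C2 of the bound chalcone is set by the tert-butyl groups of the ligand, which leave one enone face open, and C2'' is set in the same bond-forming event by approach of the partner with its aryl group anti to the first (steric, substrate-based control). C3 and C3'' are set at ring closure, where the rotating radical centres place each aroyl group trans to its neighbours, so the all-trans (1R,2R,3S,4S) isomer should form and the catalyst-set C2 is relayed to C3 and C3''. The step thus needs head-to-head regioselectivity (secured by carbonyl stabilization of the diradical), all-trans diastereoselectivity (secured by steric relief around the ring) and one enantiomer (secured by the chiral scandium complex bound at the free 2'-hydroxyl), while the two silyl ethers keep the other phenols from competing for scandium. High concentration is used because no excess alkene partner is present, and E/Z isomerization of 5 is only an energy sink since the Z isomer re-enters the cycle.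

Step 4
Reactants: 6 all-trans head-to-head cyclobutane dimer
Product: 7 hexaphenol cyclobutane (1R,2R,3S,4S)
Conditions: Bu4NF (4.4 equiv), AcOH (6 equiv), THF, 0 °C
Reagents that add atoms: none
Why: Fluoride-induced cleavage of aryl silyl ethers, driven by Si–F bond formation. The AcOH buffer keeps every phenol protonated, so no ring-B phenoxide can push open the strained C2–C3 bond by retro-1,6-addition and C3/C3'' are not enolized; no stereocentre is touched.

Step 5
Reactants: 7 hexaphenol cyclobutane
Product: 9 (2R,3S,2''R,3''S)-3,3''-biliquiritigenin (the target), via bis(quinone methide) diketone 8 (not isolated)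
Conditions: Ag2O (1.1 equiv), dry acetone/CH2Cl2, 4 Å MS, dark, 0 °C → rt; filter through Celite
Reagents that add atoms: none
Why: Proposed new method: the closest known reaction types are the Ag2O oxidation of para-alkylphenols to para-quinone methides and the strain-driven ring opening of cyclobutylcarbinyl radicals; one-electron oxidation of each ring-B phenol of 7 should give phenoxyl radicals whose spin at the para carbon is beta to the strained C2–C2'' bond, so homolysis of that bond pairs the electrons into the two quinone methides of 8 with release of ring strain, whereas C3–C3'' lies between two acyl-bearing carbons and gains nothing from cleavage. Each 2'-hydroxyl then adds to its own quinone methide carbon in a 6-exo-trig oxa-conjugate addition that rearomatizes ring B; C2 and C2'' are set by the neighbouring C3 and C3'' through a chair-like transition state with the aryl group and the C3 substituent both equatorial, giving the 2,3-trans rings of 9, which is also the more stable arrangement.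

## Compound list

1 | 2,4-dihydroxyacetophenone | CC(=O)c1ccc(O)cc1O | starting material
2 | 4-hydroxybenzaldehyde | O=Cc1ccc(O)cc1 | starting material
3 | isoliquiritigenin, (E)-1-(2,4-dihydroxyphenyl)-3-(4-hydroxyphenyl)prop-2-en-1-one | O=C(/C=C/c1ccc(O)cc1)c1ccc(O)cc1O | intermediate
4 | tert-butyldimethylsilyl chloride | CC(C)(C)[Si](C)(C)Cl | starting material
5 | 4,4'-bis-O-TBS-isoliquiritigenin, (E)-1-[4-(tert-butyldimethylsilyloxy)-2-hydroxyphenyl]-3-[4-(tert-butyldimethylsilyloxy)phenyl]prop-2-en-1-one | O=C(/C=C/c1ccc(O[Si](C)(C)C(C)(C)C)cc1)c1ccc(O[Si](C)(C)C(C)(C)C)cc1O | intermediate
6 | [(1R,2R,3S,4S)-3,4-bis[4-(tert-butyldimethylsilyloxy)phenyl]cyclobutane-1,2-diyl]bis{[4-(tert-butyldimethylsilyloxy)-2-hydroxyphenyl]methanone}, all-trans head-to-head dimer | CC(C)(C)[Si](C)(C)Oc1ccc(cc1)[C@@H]1[C@@H](C(=O)c2ccc(O[Si](C)(C)C(C)(C)C)cc2O)[C@H](C(=O)c2ccc(O[Si](C)(C)C(C)(C)C)cc2O)[C@H]1c1ccc(O[Si](C)(C)C(C)(C)C)cc1 | intermediate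
7 | [(1R,2R,3S,4S)-3,4-bis(4-hydroxyphenyl)cyclobutane-1,2-diyl]bis[(2,4-dihydroxyphenyl)methanone], all-trans | Oc1ccc(cc1)[C@@H]1[C@@H](C(=O)c2ccc(O)cc2O)[C@H](C(=O)c2ccc(O)cc2O)[C@H]1c1ccc(O)cc1 | intermediate
8 | (2R,3R)-1,4-bis(2,4-dihydroxyphenyl)-2,3-bis[(4-oxocyclohexa-2,5-dien-1-ylidene)methyl]butane-1,4-dione | O=C1C=CC(C=C1)=C[C@@H](C(=O)c1ccc(O)cc1O)[C@@H](C=C1C=CC(=O)C=C1)C(=O)c1ccc(O)cc1O | intermediate (not isolated)
9 | (2R,3S)-7-hydroxy-3-[(2R,3S)-7-hydroxy-2-(4-hydroxyphenyl)-4-oxochroman-3-yl]-2-(4-hydroxyphenyl)chroman-4-one | O=C1c2ccc(O)cc2O[C@@H](c2ccc(O)cc2)[C@@H]1[C@@H]1C(=O)c2ccc(O)cc2O[C@H]1c1ccc(O)cc1 | target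

## Step count and least certain steps

Total step count: 5. Longest linear sequence: 5 steps (1 and 2 to 9; 4 enters in step 2).

**Step 3 (key step).** Three processes are most likely to fail:
- Trapping of the short-lived bound triplet by a second chalcone may be too slow against decay and E/Z isomerization, since no excess partner is present.
- First bonding at the alpha carbon of the partner would give the head-to-tail ring.
- Facial discrimination may be poor because the partner is bulkier than the alkenes usual for this catalyst, and chelation of the product to scandium may slow turnover.

Fallback, setting out from 5 and returning at 6: 5 is dimerized by plain triplet energy transfer without Lewis acid, using Ir[dF(CF3)ppy]2(dtbbpy)PF6 in MeCN under blue light. This is the known solution photodimerization of chalcones to head-to-head cyclobutanes. The racemic all-trans dimer is isolated, that is 6 together with its mirror image, the (1S,2S,3R,4R)-dimer F1. The enantiomers are then separated by preparative chromatography on a polysaccharide-carbamate chiral phase, which gives 6 for step 4.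

**Step 5.** Four processes are most likely to fail:
- After the first scission the C3–C3'' bond may also break, giving complete cycloreversion to two chalcone units.
- The benzylic hydrogen at C2 may be lost in place of the ring bond.
- The quinone methide may undergo a prototropic shift to the conjugated enone, which erases C3/C3'', if the chelated 2'-hydroxyl closes too slowly.
- The product's own ring-B phenols may be oxidized further.

Fallback with known reactions, setting out from 3 and returning at 9:
- 3 is isomerized with NaOAc in refluxing EtOH (chalcone–flavanone isomerization) to racemic liquiritigenin F2.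
- Both phenols are silylated (TBSCl, imidazole, DMF) to the racemic bis-silyl flavanone F3.
- The enantiomers are separated on a chiral stationary phase to give the (2R)-bis-silyl flavanone F4.
- Soft enolization (TMSOTf, Et3N, CH2Cl2, 0 °C) gives the trimethylsilyl enol ether F5.
- Oxidative homocoupling with Ag2O in DMSO, the known dimerization of silyl enol ethers to 1,4-diketones, should join two C3 centres anti to their C2 aryl groups to the tetrakis-silyl biflavanone F6. Any 2,3-cis ring can be equilibrated alpha to the ketone.
- Buffered fluoride as in step 4 then gives 9.

This path gives up the cyclobutane relay and relies on resolution and on trans-selective coupling.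

**Step 4.** If the buffer is insufficient, ring-B phenoxides form and can open the strained ring by retro-1,6-addition at C2–C3, with scrambling at C3 or fragmentation; incomplete desilylation is the milder failure. Fallback, setting out from 3 and returning at 7: the phenols are protected as benzyl ethers (BnBr, K2CO3, acetone) to give 4,4'-di-O-benzylisoliquiritigenin F7. The dimerization of step 3 applied to F7 should give the tetrabenzyl all-trans dimer F8. Neutral hydrogenolysis (H2, Pd/C, EtOAc/MeOH, rt) then frees the phenols to 7 without fluoride or phenoxide.

**Step 1.** Addition may be sluggish because the aldehyde is deactivated as its phenoxide, and partial ring closure to the flavanone may occur during acidification. Fallback, setting out from 1 and 2 and returning at 3: 1 is converted to 2-hydroxy-4-(methoxymethoxy)acetophenone F9 (MOMCl, K2CO3, acetone) and 2 to 4-(methoxymethoxy)benzaldehyde F10 (MOMCl, i-Pr2NEt, CH2Cl2). Claisen–Schmidt condensation (KOH, EtOH, rt) gives the bis-MOM chalcone F11, and HCl in MeOH at rt to 40 °C removes both acetals to give 3.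

## Further compounds

F1 | step 3 | [(1S,2S,3R,4R)-3,4-bis[4-(tert-butyldimethylsilyloxy)phenyl]cyclobutane-1,2-diyl]bis{[4-(tert-butyldimethylsilyloxy)-2-hydroxyphenyl]methanone}, mirror image of 6 | CC(C)(C)[Si](C)(C)Oc1ccc(cc1)[C@H]1[C@H](C(=O)c2ccc(O[Si](C)(C)C(C)(C)C)cc2O)[C@@H](C(=O)c2ccc(O[Si](C)(C)C(C)(C)C)cc2O)[C@@H]1c1ccc(O[Si](C)(C)C(C)(C)C)cc1
F2 | step 5 | racemic liquiritigenin, 7-hydroxy-2-(4-hydroxyphenyl)chroman-4-one | O=C1CC(c2ccc(O)cc2)Oc2cc(O)ccc12
F3 | step 5 | racemic 7-(tert-butyldimethylsilyloxy)-2-[4-(tert-butyldimethylsilyloxy)phenyl]chroman-4-one | O=C1CC(c2ccc(O[Si](C)(C)C(C)(C)C)cc2)Oc2cc(O[Si](C)(C)C(C)(C)C)ccc12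
F4 | step 5 | (2R)-7-(tert-butyldimethylsilyloxy)-2-[4-(tert-butyldimethylsilyloxy)phenyl]chroman-4-one | O=C1C[C@H](c2ccc(O[Si](C)(C)C(C)(C)C)cc2)Oc2cc(O[Si](C)(C)C(C)(C)C)ccc12
F5 | step 5 | (2R)-7-(tert-butyldimethylsilyloxy)-2-[4-(tert-butyldimethylsilyloxy)phenyl]-4-(trimethylsilyloxy)-2H-chromene | C[Si](C)(C)OC1=C[C@H](c2ccc(O[Si](C)(C)C(C)(C)C)cc2)Oc2cc(O[Si](C)(C)C(C)(C)C)ccc12
F6 | step 5 | (2R,3S,2''R,3''S)-7,4',7'',4'''-tetrakis-O-(tert-butyldimethylsilyl)-3,3''-biliquiritigenin | O=C1c2ccc(O[Si](C)(C)C(C)(C)C)cc2O[C@@H](c2ccc(O[Si](C)(C)C(C)(C)C)cc2)[C@@H]1[C@@H]1C(=O)c2ccc(O[Si](C)(C)C(C)(C)C)cc2O[C@H]1c1ccc(O[Si](C)(C)C(C)(C)C)cc1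
F7 | step 4 | 4,4'-di-O-benzylisoliquiritigenin, (E)-1-[4-(benzyloxy)-2-hydroxyphenyl]-3-[4-(benzyloxy)phenyl]prop-2-en-1-one | O=C(/C=C/c1ccc(OCc2ccccc2)cc1)c1ccc(OCc2ccccc2)cc1O
F8 | step 4 | [(1R,2R,3S,4S)-3,4-bis[4-(benzyloxy)phenyl]cyclobutane-1,2-diyl]bis{[4-(benzyloxy)-2-hydroxyphenyl]methanone} | c1ccccc1COc1ccc(cc1)[C@@H]1[C@@H](C(=O)c2ccc(OCc3ccccc3)cc2O)[C@H](C(=O)c2ccc(OCc3ccccc3)cc2O)[C@H]1c1ccc(OCc2ccccc2)cc1
F9 | step 1 | 2-hydroxy-4-(methoxymethoxy)acetophenone | CC(=O)c1ccc(OCOC)cc1O
F10 | step 1 | 4-(methoxymethoxy)benzaldehyde | O=Cc1ccc(OCOC)cc1
F11 | step 1 | (E)-1-[2-hydroxy-4-(methoxymethoxy)phenyl]-3-[4-(methoxymethoxy)phenyl]prop-2-en-1-one | O=C(/C=C/c1ccc(OCOC)cc1)c1ccc(OCOC)cc1O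
A1 | alternative 1 | 3,4-bis[(S)-[5-(benzyloxy)-2-bromophenoxy][4-(benzyloxy)phenyl]methyl]furan | Brc1ccc(OCc2ccccc2)cc1O[C@@H](c1ccc(OCc2ccccc2)cc1)c1cocc1[C@H](c1ccc(OCc2ccccc2)cc1)Oc1cc(OCc2ccccc2)ccc1Br
A2 | alternative 1 | tetra-O-benzyl pentacyclic furan-fused bis(2H-chromene) | c1(OCc3ccccc3)ccc2c(c1)O[C@@H](c1ccc(OCc3ccccc3)cc1)c1c2oc2c1[C@H](c1ccc(OCc3ccccc3)cc1)Oc1cc(OCc3ccccc3)ccc12
A3 | alternative 2 | (2S,3E,5E,7S)-2,7-bis{[4-(triisopropylsilyloxy)benzyl]oxy}octa-3,5-diene | C[C@H](OCc1ccc(O[Si](C(C)C)(C(C)C)C(C)C)cc1)/C=C/C=C/[C@H](C)OCc1ccc(O[Si](C(C)C)(C(C)C)C(C)C)cc1
A4 | alternative 2 | anti,anti-1,4-bis[4-(triisopropylsilyloxy)phenyl]-2,3-di[(E)-prop-1-enyl]butane-1,4-diol | O[C@@H](c1ccc(O[Si](C(C)C)(C(C)C)C(C)C)cc1)[C@@H](/C=C/C)[C@H](/C=C/C)[C@@H](O)c1ccc(O[Si](C(C)C)(C(C)C)C(C)C)cc1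
A5 | alternative 3 | diethyl 2,3-bis[4-(benzyloxy)benzoyl]butanedioate (stereolabile alpha centres) | CCOC(=O)C(C(=O)c1ccc(OCc2ccccc2)cc1)C(C(=O)OCC)C(=O)c1ccc(OCc2ccccc2)cc1
A6 | alternative 3 | exo,exo-4,8-bis[4-(benzyloxy)phenyl]-3,7-dioxabicyclo[3.3.0]octane-2,6-dione | O=C1O[C@@H](c2ccc(OCc3ccccc3)cc2)[C@H]2[C@@H]1[C@H](c1ccc(OCc3ccccc3)cc1)OC2=O
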